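The south run and the north-west run climb alike: between 3.00 min and 6.00 min they make target at 0.947 mM min⁻¹ and 0.953 mM min⁻¹, though the south flask holds 12 mM of solid reagent and the north-west flask 27 mM.

| flask | substrate | solid reagent | remark | time |
|---|---|---|---|---|
| south | 20 mM | 12 mM | run made earlier |  |
| north-west | 20 mM | 27 mM | run made earlier |  |
| south-east | 10 mM | 18 mM | run made earlier |  |
| flask | 20 mM | 18.0 mM |  | 10 min |

- south (time / min: target / %, substrate / %): 0.500: 0.4, 100.4; 1.50: 3.8, 95.1; 3.00: 10.4, 89.7; 4.00: 15.5, 84.7; 6.00: 24.6, 74.4
- north-west (time / min: target / %, substrate / %): 0.500: 0.8, 98.9; 0.833: 0.5, 98.0; 1.50: 3.1, 96.0; 3.00: 9.9, 89.5; 6.00: 24.2, 73.6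
- south-east (time / min: target / %, substrate / %): 0.500: 1.4, 98.5; 0.833: 1.3, 99.8; 1.50: 4.7, 95.3; 3.00: 13.4, 86.3; 6.00: 33.0, 64.4

(each reading ± 0.5 percentage points)

- solid reagent is a solid; its amount is given per volume of the solution
- at the start none of the solid reagent is in solution

- how much target there is at 10 min, in percent of the substrate charged
- the change that raises the amount of target at 10 min, in percent of the substrate charged most ("none" if none brings more than 2 percentage points) (theta / zeta / none)
- amount of target at 10 min, in percent of the substrate charged, after theta

- theta: doubling the dissolution coefficient of the solid reagent, all else as stated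
- zeta: doubling the solubility of the solid reagent, all else as stated

In the same window the south-east run makes 0.653 mM min⁻¹, at a mean c(substrate) of 7.54 mM against 16.4 mM in the south run. These two runs differ in solid reagent as well as in substrate; taking the charge of solid reagent as without effect, as the south and north-west rates suggest, they give the apparent order n, the logarithm of the rate ratio over the logarithm of the concentration ratio:

n = 0.476

The earlier runs start flat, so the target curve of the asked flask is drawn flat at first. The south line reaches zero at 0.803 min, and this knee is taken over. Past it my reckoning sets the slope near 1.04 mM min⁻¹ and lets it sink with substrate, towards a level of 90.0% if one solid reagent gives one target, which would make solid reagent the limiting reagent. My reckoning replaces the sinking slope by its value at mean c(substrate), over 9.20 min: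

first pass: mean c(substrate) 15.2 mM, target 8.40 mM, or 42.0%

second pass: mean c(substrate) 15.8 mM, target 8.55 mM, or 42.8%

My estimate is the mean of the passes, 42.4%, and the passes differ by 0.76 percentage points.

The forecast gives 42%, 57% after theta, and zeta as best, reasoning “dissolution doesn't depend on the solid loading”.

The flask gives 42.6%, 0.20 points from my estimate. Theta adds 19 points and reaches 61.4%; zeta adds 22 points.

    substrate + partner → target (k = 0.543 M⁻¹ s⁻¹)
    substrate + 2 partner → side product (k = 14.5 M⁻² s⁻¹)
    solid reagent ⇌ partner, rate k3*(cs3 - [partner]) while solid is left; crystals form when [partner] > cs3 (solubility = 8.70 mM, k = 0.00280 s⁻¹)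

For the neighbour flask with 50 mM of substrate, all else as in the asked flask, the same two passes with n give 13.7 mM and 13.8 mM of target, so 27.5%; at 10 min that flask holds 23.5% of target.

The earlier runs and the new flask were computed with made-up constants; noise was put on by code.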